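A direct plan would use the hidden C2 symmetry of the 9,9'-epoxylignan skeleton: the hydrogenated, O-pivaloylated C6–C3 acid would be loaded on (S)-4-benzyloxazolidinone (imide A1) and its titanium enolate dimerised oxidatively at C8–C8' to the bis-imide A2.
Hydride reduction and acid-catalysed cyclodehydration would then give the symmetric trans-dibenzyloxolane A3; one benzylic CH2 would be oxidised with DDQ to the aryl ketone A4, and an oxazaborolidine-catalysed borane reduction would finish.
Weakest would be the quinone-methide benzylic oxidation of A3: it would have to stop after mono-oxidation of one of two identical benzylic positions of an unprotected bis-phenol, on the most valuable material of the sequence, against over-oxidation and oligomerisation, and could only be run to partial conversion with recycling.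
Second would be the oxidative enolate dimerisation: a radical-type coupling whose dl/meso outcome is not secured by the auxiliary, reached only after several steps (saturation, auxiliary loading, phenol masking) that add no skeletal complexity, and spending two auxiliaries on a symmetric compound that must later be desymmetrised.
Third would be the closing ketone reduction: C7 would be created last, by reagent control next to an epimerisable C8 and two free phenols, after a CH2 → C=O → CHOH detour that only repairs the symmetry of A3.

**Plan of the new route**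
The target is cut at C7–C8 (allyl transfer from boron to an aldehyde, the key step), then at C7'–C8' (1,2-metalate shift); the C8'–H bond is made last. The oxolane ring is bought as a 2,5-dihydrofuran-3-yl boronate and is never opened or closed; the two aryl arms are attached to it one after the other.
Enabling feature: C8 is a ring carbon of the oxolane flanked by the exocyclic carbinol C7 and by C8', whose exocyclic neighbour C7' ends as a CH2. An allyl unit C7'(B)–C8'=C8 can therefore be laid through the ring; its C8'=C8 bond is held in the five-membered ring with C9 trans to C7', so a closed chair transition state can only give the 7,8-anti pair. The transposed C8'=C7' benzylidene is a homoallylic alcohol, which lets the C7 hydroxyl direct hydrogen to C8' (3,4-trans).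
C7 is set by a chiral Brønsted acid, C8 in the same event by ring geometry, C8' by relay from C7; the configuration at C7' of the boronate and the benzylidene geometry are both erased when C7' becomes CH2.
No symmetric intermediate exists, so there is no benzylic oxidation, no enolate dimerisation and no ketone reduction; C7 is born as the carbinol.

Key step: step 5

Numbering: lignan numbering is used (C7/C7' benzylic carbons, C8/C8' ring carbons, C9/C9' the OCH2 groups; C7 carries the hydroxyl).
Assumption: the sense of induction of the BINOL-derived phosphoric acid is taken from the re-face preference the (R)-acid shows with aryl aldehydes, so the (S)-acid is specified for the si-face addition that gives (7S); should the sense be opposite on this boronate, the (R)-acid would be used.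

**Step 1**
Reactants: 1 syringaldehyde (4-hydroxy-3,5-dimethoxybenzaldehyde)
Product: 2 3,5-dimethoxy-4-(triisopropylsilyloxy)benzaldehyde
Conditions: TIPSCl (1.2 equiv), imidazole (2.5 equiv), DMF, rt
Reagents that add atoms: chlorotriisopropylsilane, CC(C)[Si](Cl)(C(C)C)C(C)C
Why: Imidazole-promoted O-silylation of the phenol; the TIPS ether should survive s-BuLi (no ring hydrogen ortho to the silyloxy group, so no anionic silyl migration), the Brønsted acid and the hydrogenation, and is removed at the end by fluoride without acid.

**Step 2**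
Reactants: 2 3,5-dimethoxy-4-(triisopropylsilyloxy)benzaldehyde (about half of the batch; the rest is kept for step 5)
Product: 3 [3,5-dimethoxy-4-(triisopropylsilyloxy)phenyl]methanol
Conditions: NaBH4 (0.6 equiv), THF/MeOH, 0 °C
Reagents that add atoms: none
Why: Borohydride reduction of the aldehyde to the primary benzylic alcohol; the aryl silyl ether is inert at 0 °C and no stereocentre is formed.

**Step 3**
Reactants: 3 [3,5-dimethoxy-4-(triisopropylsilyloxy)phenyl]methanol
Product: 4 3,5-dimethoxy-4-(triisopropylsilyloxy)benzyl N,N-diisopropylcarbamate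
Conditions: i-Pr2NCOCl (1.3 equiv), Et3N (1.5 equiv), CH2Cl2, reflux
Reagents that add atoms: N,N-diisopropylcarbamoyl chloride, CC(C)N(C(C)C)C(Cl)=O
Why: O-carbamoylation; the hindered carbamate serves both as the dipole-stabilising, lithium-coordinating group for α-lithiation and as the leaving group of the 1,2-shift in step 4.

**Step 4**
Reactants: 4 3,5-dimethoxy-4-(triisopropylsilyloxy)benzyl N,N-diisopropylcarbamate; 5 2-(2,5-dihydrofuran-3-yl)-4,4,5,5-tetramethyl-1,3,2-dioxaborolane
Product: 8 racemic 2-{(2,5-dihydrofuran-3-yl)[3,5-dimethoxy-4-(triisopropylsilyloxy)phenyl]methyl}-4,4,5,5-tetramethyl-1,3,2-dioxaborolane, via α-lithiated carbamate 6 (not isolated), via lithium boronate complex 7 (not isolated)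
Conditions: s-BuLi (1.2 equiv), TMEDA (1.2 equiv), Et2O, −78 °C; 5 (1.2 equiv), −78 °C; warm to rt (brief reflux if needed); aq. NH4Cl; rapid filtration through deactivated silica
Reagents that add atoms: none
Why: Lithiation–borylation (carbamate-directed benzylic lithiation, boronate complex formation, then 1,2-metalate rearrangement in which the dihydrofuranyl group migrates from boron to C7' with loss of carbamate, a Matteson-type homologation) forms the C7'–C8' bond and places boron on C7' of the allyl unit; racemic material suffices because C7' ends as a CH2.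

**Step 5**
Reactants: 8 racemic 2-{(2,5-dihydrofuran-3-yl)[3,5-dimethoxy-4-(triisopropylsilyloxy)phenyl]methyl}-4,4,5,5-tetramethyl-1,3,2-dioxaborolane (2.2 equiv); 2 3,5-dimethoxy-4-(triisopropylsilyloxy)benzaldehyde (1.0 equiv)
Product: 10 (S)-[3,5-dimethoxy-4-(triisopropylsilyloxy)phenyl]{(3R,4E)-4-[3,5-dimethoxy-4-(triisopropylsilyloxy)benzylidene]oxolan-3-yl}methanol, via pinacol borate ester 9 (not isolated)
Conditions: (S)-TRIP [(S)-3,3'-bis(2,4,6-triisopropylphenyl)-1,1'-binaphthyl-2,2'-diyl hydrogen phosphate] (10 mol%), 4 Å molecular sieves, toluene, −40 → −20 °C; aq. NaHCO3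
Reagents that add atoms: none
Why: Brønsted-acid-catalysed allylboration of an aldehyde through a closed Zimmerman–Traxler chair, the closest known reactions being the phosphoric-acid-catalysed crotylboration of aryl aldehydes and the kinetic resolution of racemic α-substituted allyl pinacolboronates under the same catalysis. C7–C8 forms at the γ-carbon (ring C8) of the unit C7'(B)–C8'=C8 while boron passes to the aldehyde oxygen and the double bond moves to C8'=C7'; no ring is closed, the oxolane is carried through intact, and the cyclic transition state excludes attack through C7'. C8 is set by the substrate: inside the five-membered ring C9 is necessarily trans to C7' across C8'=C8, so it sits equatorial in the chair like the methyl group of an (E)-crotylboronate and only the 7,8-anti pair can form. C7 is set by the catalyst: the acid hydrogen-bonds to the pseudo-axial boronate oxygen and to the formyl C–H and exposes the si face of the aldehyde (aryl equatorial), giving (7S) and with it (8R). The selectivity needed is catalyst control over the α-stereocentre of the reagent: the (S)-enantiomer of 8 can place its aryl group axial in the favoured chair and should react fast (hence the excess of racemic 8), while any product formed from the (R)-enantiomer through the equatorial chair has the same C7/C8 configuration and differs only in benzylidene geometry. The pinacol ester should show negligible uncatalysed background reaction at −40 °C, and both alkene isomers converge in step 6.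

**Step 6**
Reactants: 10 (S)-[3,5-dimethoxy-4-(triisopropylsilyloxy)phenyl]{(3R,4E)-4-[3,5-dimethoxy-4-(triisopropylsilyloxy)benzylidene]oxolan-3-yl}methanol
Product: 11 (S)-[3,5-dimethoxy-4-(triisopropylsilyloxy)phenyl]{(3R,4R)-4-[3,5-dimethoxy-4-(triisopropylsilyloxy)benzyl]oxolan-3-yl}methanol
Conditions: H2 (1 atm), [Ir(cod)(PCy3)(py)]PF6 (5 mol%), CH2Cl2, 0 °C → rt
Reagents that add atoms: none
Why: Hydroxyl-directed homogeneous hydrogenation with Crabtree's catalyst: the cationic monovalent iridium centre binds the C7 hydroxyl and the exocyclic C8'=C7' bond of this homoallylic alcohol and delivers hydrogen to the ring face that carries the C8 side chain, so the new benzyl group at C8' ends trans to it (4R), whereas undirected steric delivery would give the cis ring.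

**Step 7**
Reactants: 11 (S)-[3,5-dimethoxy-4-(triisopropylsilyloxy)phenyl]{(3R,4R)-4-[3,5-dimethoxy-4-(triisopropylsilyloxy)benzyl]oxolan-3-yl}methanol
Product: 12 (S)-(4-hydroxy-3,5-dimethoxyphenyl)[(3R,4R)-4-(4-hydroxy-3,5-dimethoxybenzyl)oxolan-3-yl]methanol (CNP0257794.1)
Conditions: TBAF (2.5 equiv), AcOH (2.5 equiv), THF, 0 °C; pH 7 buffer
Reagents that add atoms: none
Why: Buffered fluoride cleavage of both aryl silyl ethers; no acid is present that could ionise the p-hydroxybenzylic alcohol to a quinone methide, and no stereocentre is touched.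

**Compound list**
1 | syringaldehyde (4-hydroxy-3,5-dimethoxybenzaldehyde) | COc1cc(C=O)cc(OC)c1O | starting material
2 | 3,5-dimethoxy-4-(triisopropylsilyloxy)benzaldehyde | COc1cc(C=O)cc(OC)c1O[Si](C(C)C)(C(C)C)C(C)C | intermediate
3 | [3,5-dimethoxy-4-(triisopropylsilyloxy)phenyl]methanol | COc1cc(CO)cc(OC)c1O[Si](C(C)C)(C(C)C)C(C)C | intermediate
4 | 3,5-dimethoxy-4-(triisopropylsilyloxy)benzyl N,N-diisopropylcarbamate | COc1cc(COC(=O)N(C(C)C)C(C)C)cc(OC)c1O[Si](C(C)C)(C(C)C)C(C)C | intermediate
5 | 2-(2,5-dihydrofuran-3-yl)-4,4,5,5-tetramethyl-1,3,2-dioxaborolane | CC1(C)OB(C2=CCOC2)OC1(C)C | starting material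
6 | α-lithiated carbamate: [3,5-dimethoxy-4-(triisopropylsilyloxy)phenyl](N,N-diisopropylcarbamoyloxy)methyllithium, racemic | [Li]C(OC(=O)N(C(C)C)C(C)C)c1cc(OC)c(O[Si](C(C)C)(C(C)C)C(C)C)c(OC)c1 | intermediate
7 | lithium boronate complex formed from 6 and 5, racemic | [Li+].CC1(C)O[B-](C2=CCOC2)(C(OC(=O)N(C(C)C)C(C)C)c2cc(OC)c(O[Si](C(C)C)(C(C)C)C(C)C)c(OC)c2)OC1(C)C | intermediate
8 | racemic 2-{(2,5-dihydrofuran-3-yl)[3,5-dimethoxy-4-(triisopropylsilyloxy)phenyl]methyl}-4,4,5,5-tetramethyl-1,3,2-dioxaborolane | CC1(C)OB(C(C2=CCOC2)c2cc(OC)c(O[Si](C(C)C)(C(C)C)C(C)C)c(OC)c2)OC1(C)C | intermediate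
9 | O-pinacolboryl derivative (borate ester) of 10 | COc1cc(/C=C2/COC[C@@H]2[C@H](OB3OC(C)(C)C(C)(C)O3)c2cc(OC)c(O[Si](C(C)C)(C(C)C)C(C)C)c(OC)c2)cc(OC)c1O[Si](C(C)C)(C(C)C)C(C)C | intermediate
10 | (S)-[3,5-dimethoxy-4-(triisopropylsilyloxy)phenyl]{(3R,4E)-4-[3,5-dimethoxy-4-(triisopropylsilyloxy)benzylidene]oxolan-3-yl}methanol | COc1cc(/C=C2/COC[C@@H]2[C@H](O)c2cc(OC)c(O[Si](C(C)C)(C(C)C)C(C)C)c(OC)c2)cc(OC)c1O[Si](C(C)C)(C(C)C)C(C)C | intermediate
11 | (S)-[3,5-dimethoxy-4-(triisopropylsilyloxy)phenyl]{(3R,4R)-4-[3,5-dimethoxy-4-(triisopropylsilyloxy)benzyl]oxolan-3-yl}methanol | COc1cc(C[C@H]2COC[C@@H]2[C@H](O)c2cc(OC)c(O[Si](C(C)C)(C(C)C)C(C)C)c(OC)c2)cc(OC)c1O[Si](C(C)C)(C(C)C)C(C)C | intermediate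
12 | (S)-(4-hydroxy-3,5-dimethoxyphenyl)[(3R,4R)-4-(4-hydroxy-3,5-dimethoxybenzyl)oxolan-3-yl]methanol | COc1cc(C[C@H]2COC[C@@H]2[C@H](O)c2cc(OC)c(O)c(OC)c2)cc(OC)c1O | target

**Count and risks**
Total step count: 7. Longest linear sequence: 7 steps (1 → 2 → 3 → 4 → 8 → 10 → 11 → 12).

Step 5. What may go wrong: the acid may fail to override the bias of the α-stereocentre of 8 (low enantiofacial control), or allyl transfer from the hindered boronate to the electron-rich aldehyde may be so slow that 1,3-boron migration and protodeboronation of 8 take over. The fallback sets out from 5 and 2 and returns at 10. One-carbon Matteson homologation of 5 (BrCH2Cl, n-BuLi, THF, −78 °C → rt) should give the achiral 2-[(2,5-dihydrofuran-3-yl)methyl]-4,4,5,5-tetramethyl-1,3,2-dioxaborolane F1, which has no α-stereocentre. Its (S)-TRIP-catalysed addition to 2, the ring analogue of an (E)-crotylboration, should give (S)-[3,5-dimethoxy-4-(triisopropylsilyloxy)phenyl][(3R)-4-methylideneoxolan-3-yl]methanol F2. The second aryl group would then be brought in by cross-metathesis of the exocyclic methylene with 3,5-dimethoxy-4-(triisopropylsilyloxy)styrene F3 (from 2 with Ph3P=CH2), using the second-generation Grubbs catalyst RuCl2(H2IMes)(PCy3)(=CHPh) in CH2Cl2 at 40 °C. This should give 10 as an E/Z mixture, which step 6 accepts.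

Step 6. What may go wrong: hydroxyl direction may be outweighed by steric approach (hydrogen then enters anti to the C8 side chain and the cis-oxolane results), or the iridium hydride may move the double bond into the ring so that C8 is lost. The fallback sets out from 10 and returns at 12. The carbinol is capped (TESOTf, 2,6-lutidine, CH2Cl2, −78 °C) to give triethyl{(S)-[3,5-dimethoxy-4-(triisopropylsilyloxy)phenyl][(3R,4E)-4-(3,5-dimethoxy-4-(triisopropylsilyloxy)benzylidene)oxolan-3-yl]methoxy}silane F4, so that no directing group remains. The single (E)-isomer is then hydrogenated under catalyst control with a chiral monovalent iridium N,P complex, [Ir(cod)(t-Bu-PHOX)]BArF (H2 50 bar, CH2Cl2); both ligand enantiomers are tested and the one that delivers hydrogen to the C8' face cis to the side chain is kept. The resulting triethylsilyl ether of 11, F5, should lose all three silyl groups under the fluoride conditions of step 7 and give 12 directly.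

Step 4. What may go wrong: ring lithiation between a methoxy group and the carbamoyloxymethyl group may compete with benzylic lithiation, the boronate complex may revert instead of rearranging, or 8 may be lost on isolation by protodeboronation or boron migration. The fallback sets out from 5 and returns at 8. Matteson homologation of 5 with the dichloromethyl carbenoid (CH2Cl2, n-BuLi, THF, −100 °C; ZnCl2, → rt) should give 2-[chloro(2,5-dihydrofuran-3-yl)methyl]-4,4,5,5-tetramethyl-1,3,2-dioxaborolane F6. Commercial 4-bromo-2,6-dimethoxyphenol is silylated (TIPSCl, imidazole, DMF) to 5-bromo-1,3-dimethoxy-2-(triisopropylsilyloxy)benzene F7 and converted (Mg, THF) into [3,5-dimethoxy-4-(triisopropylsilyloxy)phenyl]magnesium bromide F8, which is added to F6 at −78 °C. On warming, the aryl group should migrate from boron to carbon with loss of chloride and give 8; the aryl arm thus arrives as the nucleophile instead of as the carbenoid.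

**Further compounds**
F1 | step 5 | 2-[(2,5-dihydrofuran-3-yl)methyl]-4,4,5,5-tetramethyl-1,3,2-dioxaborolane | CC1(C)OB(CC2=CCOC2)OC1(C)C
F2 | step 5 | (S)-[3,5-dimethoxy-4-(triisopropylsilyloxy)phenyl][(3R)-4-methylideneoxolan-3-yl]methanol | C=C1COC[C@@H]1[C@H](O)c1cc(OC)c(O[Si](C(C)C)(C(C)C)C(C)C)c(OC)c1
F3 | step 5 | 3,5-dimethoxy-4-(triisopropylsilyloxy)styrene | C=Cc1cc(OC)c(O[Si](C(C)C)(C(C)C)C(C)C)c(OC)c1
F4 | step 6 | triethyl{(S)-[3,5-dimethoxy-4-(triisopropylsilyloxy)phenyl][(3R,4E)-4-(3,5-dimethoxy-4-(triisopropylsilyloxy)benzylidene)oxolan-3-yl]methoxy}silane | COc1cc(/C=C2/COC[C@@H]2[C@H](O[Si](CC)(CC)CC)c2cc(OC)c(O[Si](C(C)C)(C(C)C)C(C)C)c(OC)c2)cc(OC)c1O[Si](C(C)C)(C(C)C)C(C)C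
F5 | step 6 | triethyl{(S)-[3,5-dimethoxy-4-(triisopropylsilyloxy)phenyl][(3R,4R)-4-(3,5-dimethoxy-4-(triisopropylsilyloxy)benzyl)oxolan-3-yl]methoxy}silane | COc1cc(C[C@H]2COC[C@@H]2[C@H](O[Si](CC)(CC)CC)c2cc(OC)c(O[Si](C(C)C)(C(C)C)C(C)C)c(OC)c2)cc(OC)c1O[Si](C(C)C)(C(C)C)C(C)C
F6 | step 4 | 2-[chloro(2,5-dihydrofuran-3-yl)methyl]-4,4,5,5-tetramethyl-1,3,2-dioxaborolane, racemic | CC1(C)OB(C(Cl)C2=CCOC2)OC1(C)C
F7 | step 4 | 5-bromo-1,3-dimethoxy-2-(triisopropylsilyloxy)benzene | COc1cc(Br)cc(OC)c1O[Si](C(C)C)(C(C)C)C(C)C
F8 | step 4 | [3,5-dimethoxy-4-(triisopropylsilyloxy)phenyl]magnesium bromide | COc1cc([Mg]Br)cc(OC)c1O[Si](C(C)C)(C(C)C)C(C)C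
A1 | direct plan | 4-{3-[(4S)-4-benzyl-2-oxo-1,3-oxazolidin-3-yl]-3-oxopropyl}-2,6-dimethoxyphenyl pivalate | COc1cc(CCC(=O)N2C(=O)OC[C@@H]2Cc2ccccc2)cc(OC)c1OC(=O)C(C)(C)C
A2 | direct plan | (2R,3R)-1,4-bis[(4S)-4-benzyl-2-oxo-1,3-oxazolidin-3-yl]-2,3-bis(3,5-dimethoxy-4-pivaloyloxybenzyl)butane-1,4-dione | O=C([C@H](Cc1cc(OC)c(OC(=O)C(C)(C)C)c(OC)c1)[C@@H](Cc1cc(OC)c(OC(=O)C(C)(C)C)c(OC)c1)C(=O)N1C(=O)OC[C@@H]1Cc1ccccc1)N1C(=O)OC[C@@H]1Cc1ccccc1
A3 | direct plan | (3R,4R)-3,4-bis(4-hydroxy-3,5-dimethoxybenzyl)oxolane | COc1cc(C[C@H]2COC[C@@H]2Cc2cc(OC)c(O)c(OC)c2)cc(OC)c1O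
A4 | direct plan | (4-hydroxy-3,5-dimethoxyphenyl)[(3R,4R)-4-(4-hydroxy-3,5-dimethoxybenzyl)oxolan-3-yl]methanone | COc1cc(C[C@H]2COC[C@@H]2C(=O)c2cc(OC)c(O)c(OC)c2)cc(OC)c1O
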